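**Retrosynthetic overview**

1. Target 16 ⇐ MOM removal from 15 ⇐ para-Claisen–Cope rearrangement of 5-O-prenyl ether 13 (forms the C8–prenyl bond; the prenyl ether first masks the 5-OH).
2. 13 ⇐ one-pot organocatalytic asymmetric epoxidation / Wharton transposition of the α-branched enal 10 (sets the only stereocentre and builds the 2-hydroxy-3-methylbut-3-enyl chain).
3. 10 ⇐ Mitsunobu prenylation of 9 ⇐ cross-metathesis of 6-allyl phenol 8 with methacrolein ⇐ aromatic Claisen rearrangement of 5-O-allyl ether 6 (C6–C bond).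
4. 6 ⇐ tri-MOM-orobol 5 ⇐ orobol 4 ⇐ phloroglucinol 1 + 3,4-dihydroxyphenylacetic acid 2.
5. Ring order: rings A and B are bought; ring C (the pyranone) is the only ring formed, in step 1; all later steps are side-chain chemistry on ring A.

Assumption: the quinidine-derived primary amine/(S)-TRIP ion pair is taken to deliver H2O2 to the β-Re face of enal 10 (the sense needed for the (R)-carbinol); I could not confirm which pseudoenantiomer does this, so if a test run shows the opposite sense the quinine-derived amine/(R)-TRIP pair is used instead.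

**Route**

Step 1
Reactants: 1 phloroglucinol; 2 3,4-dihydroxyphenylacetic acid
Product: 4 orobol (3-(3,4-dihydroxyphenyl)-5,7-dihydroxy-4H-chromen-4-one), via deoxybenzoin 3 (not isolated)
Conditions: BF3·OEt2, 90 °C; then DMF, MsCl, 70 °C
Reagents that add atoms: N,N-dimethylformamide, CN(C)C=O
Why: Friedel–Crafts C-acylation of symmetric phloroglucinol gives a single deoxybenzoin, whose chelated enol is C-formylated by the DMF/MsCl Vilsmeier reagent and closes onto either (equivalent) ortho-hydroxyl with loss of Me2NH, the standard one-pot deoxybenzoin route to polyhydroxyisoflavones.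

Step 2
Reactants: 4 orobol
Product: 5 7,3',4'-tri-O-(methoxymethyl)orobol (5-OH free)
Conditions: MOMCl (3.3 equiv), iPr2NEt, DMF, 0 °C to rt
Reagents that add atoms: chloromethyl methyl ether, COCCl
Why: Williamson-type acetalisation protects the three non-chelated phenols, while the 5-OH, hydrogen-bonded to the C4 carbonyl, stays free.

Step 3
Reactants: 5 7,3',4'-tri-O-MOM-orobol
Product: 6 5-O-allyl-7,3',4'-tri-O-MOM-orobol
Conditions: allyl bromide, K2CO3, DMF, 60 °C
Reagents that add atoms: allyl bromide, C=CCBr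
Why: Williamson O-alkylation of the remaining chelated phenol under more forcing conditions (polar aprotic solvent, heat).

Step 4
Reactants: 6 5-O-allyl-7,3',4'-tri-O-MOM-orobol
Product: 8 6-allyl-7,3',4'-tri-O-MOM-orobol (5-OH free), via C6-allyl dienone 7 (not isolated)
Conditions: PhNEt2, 195 °C
Reagents that add atoms: none
Why: Aromatic Claisen rearrangement, in which the [3,3] shift from O5 can only reach C6 (the other ortho carbon is the ring fusion) and the dienone enolises to the 6-allyl phenol, fixing the C6 regiochemistry.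

Step 5
Reactants: 8 6-allyl-7,3',4'-tri-O-MOM-orobol
Product: 9 (E)-2-methyl-4-(7,3',4'-tri-O-MOM-orobol-6-yl)but-2-enal
Conditions: methacrolein (10 equiv), second-generation Hoveyda–Grubbs catalyst RuCl2(H2IMes)(=CH-C6H4-2-OiPr) (5 mol%), 1,4-benzoquinone (10 mol%), CH2Cl2, 40 °C
Reagents that add atoms: methacrolein, CC(=C)C=O
Why: Olefin cross-metathesis of the only alkene in the molecule with a 1,1-disubstituted electron-poor partner gives the trisubstituted (E)-enal with loss of ethylene, benzoquinone suppressing Ru–H isomerisation of the o-allylphenol.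

Step 6
Reactants: 9 (E)-enal with free 5-OH
Product: 10 (E)-2-methyl-4-(5-O-prenyl-7,3',4'-tri-O-MOM-orobol-6-yl)but-2-enal
Conditions: prenol, PPh3, DIAD, THF, 0 °C to rt
Reagents that add atoms: 3-methylbut-2-en-1-ol (prenol), CC(C)=CCO
Why: Mitsunobu etherification of the acidic chelated phenol under neutral conditions installs a prenyl ether that masks the ortho-phenol for the next step and is the latent C8 prenyl group.

Step 7
Reactants: 10 5-O-prenyl (E)-enal
Product: 13 6-[(2R)-2-hydroxy-3-methylbut-3-enyl]-5-O-prenyl-7,3',4'-tri-O-MOM-orobol, via epoxy aldehyde 11 (not isolated), via epoxy hydrazone 12 (not isolated)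
Conditions: 9-amino(9-deoxy)epiquinidine (10 mol%), (S)-TRIP (10 mol%), 50% aq. H2O2 (1.3 equiv), THF, 40 °C; then MeOH, N2H4·H2O (3 equiv), AcOH (0.3 equiv), 0 °C to rt
Reagents that add atoms: hydrogen peroxide, OO
Why: Proposed new method: the primary amine condenses with the α-branched enal (which secondary amines activate poorly) to an iminium whose chiral phosphate counter-anion hydrogen-bonds H2O2 and delivers it to the β-Re face, the β-hydroperoxy enamine closes the epoxide with loss of water to give the non-enolisable (2S,3R)-epoxy aldehyde 11, and hydrazine added to the same flask forms hydrazone 12, which undergoes Wharton transposition (acid-assisted opening of the C2–O bond to an alkenyl diazene, loss of N2, protonation) to the exo-methylene carbinol; the C3–O bond is never broken, so the (R) centre is set solely by the catalyst-controlled epoxidation, the O-prenyl alkene is inert to this nucleophilic oxidant and no free ortho-phenol is present to add to the iminium; the closest known reaction types are the amine-catalysed asymmetric epoxidation of α-branched enals with H2O2 and the Wharton transposition of α,β-epoxy carbonyl compounds, which to my knowledge have not been merged in one flask for an α-branched enal or used on a polyoxygenated isoflavone.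

Step 8
Reactants: 13 5-O-prenyl (R)-allylic alcohol
Product: 15 6-[(2R)-2-hydroxy-3-methylbut-3-enyl]-8-prenyl-7,3',4'-tri-O-MOM-orobol (5-OH free), via C6 dienone 14 (not isolated)
Conditions: Eu(fod)3 (15 mol%; fod = 6,6,7,7,8,8,8-heptafluoro-2,2-dimethyloctane-3,5-dionate), PhCl, 80 °C
Reagents that add atoms: none
Why: para-Claisen–Cope rearrangement, in which Lewis-acid chelation at O5/C4=O triggers the [3,3] shift to the blocked C6 and the dienone relays the 1,1-dimethylallyl group by Cope rearrangement to C8 as a normal prenyl group before enolising; the remote carbinol centre is untouched.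

Step 9
Reactants: 15 tri-O-MOM-protected target
Product: 16 target, 3-(3,4-dihydroxyphenyl)-5,7-dihydroxy-6-[(2R)-2-hydroxy-3-methylbut-3-en-1-yl]-8-(3-methylbut-2-en-1-yl)-4H-chromen-4-one
Conditions: HCl (1.25 M in MeOH), 30 °C
Reagents that add atoms: none
Why: Acid-catalysed acetal exchange (MOM solvolysis) under mild conditions of the kind that spare ortho-prenyl phenols; the secondary allylic alcohol should not ionise at this acidity, so the stereocentre is retained.

**Compound list**

1 | phloroglucinol (benzene-1,3,5-triol) | Oc1cc(O)cc(O)c1 | starting material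
2 | 3,4-dihydroxyphenylacetic acid | OC(=O)Cc1ccc(O)c(O)c1 | starting material
3 | 2-(3,4-dihydroxyphenyl)-1-(2,4,6-trihydroxyphenyl)ethanone (deoxybenzoin, not isolated) | O=C(Cc1ccc(O)c(O)c1)c1c(O)cc(O)cc1O | intermediate
4 | orobol, 3-(3,4-dihydroxyphenyl)-5,7-dihydroxy-4H-chromen-4-one | O=c1c(-c2ccc(O)c(O)c2)coc2cc(O)cc(O)c12 | intermediate
5 | 3-[3,4-bis(methoxymethoxy)phenyl]-5-hydroxy-7-(methoxymethoxy)-4H-chromen-4-one | COCOc1ccc(-c2coc3cc(OCOC)cc(O)c3c2=O)cc1OCOC | intermediate
6 | 5-(allyloxy)-3-[3,4-bis(methoxymethoxy)phenyl]-7-(methoxymethoxy)-4H-chromen-4-one | COCOc1ccc(-c2coc3cc(OCOC)cc(OCC=C)c3c2=O)cc1OCOC | intermediate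
7 | 6-allyl-3-[3,4-bis(methoxymethoxy)phenyl]-7-(methoxymethoxy)-6H-chromene-4,5-dione (ortho-Claisen dienone, not isolated) | COCOc1ccc(C2=COC3=C(C2=O)C(=O)C(CC=C)C(OCOC)=C3)cc1OCOC | intermediate
8 | 6-allyl-3-[3,4-bis(methoxymethoxy)phenyl]-5-hydroxy-7-(methoxymethoxy)-4H-chromen-4-one | COCOc1ccc(-c2coc3cc(OCOC)c(CC=C)c(O)c3c2=O)cc1OCOC | intermediate
9 | (E)-4-{3-[3,4-bis(methoxymethoxy)phenyl]-5-hydroxy-7-(methoxymethoxy)-4-oxo-4H-chromen-6-yl}-2-methylbut-2-enal | COCOc1ccc(-c2coc3cc(OCOC)c(C/C=C(C)/C=O)c(O)c3c2=O)cc1OCOC | intermediate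
10 | (E)-4-{3-[3,4-bis(methoxymethoxy)phenyl]-7-(methoxymethoxy)-5-(3-methylbut-2-enyloxy)-4-oxo-4H-chromen-6-yl}-2-methylbut-2-enal | COCOc1ccc(-c2coc3cc(OCOC)c(C/C=C(C)/C=O)c(OCC=C(C)C)c3c2=O)cc1OCOC | intermediate
11 | (2S,3R)-2-methyl-3-{[5-O-prenyl-7,3',4'-tri-O-MOM-orobol-6-yl]methyl}oxirane-2-carbaldehyde (CHO trans to the arylmethyl group; not isolated) | O=C[C@@]1(C)O[C@@H]1Cc1c(OCOC)cc2occ(-c3ccc(OCOC)c(OCOC)c3)c(=O)c2c1OCC=C(C)C | intermediate
12 | hydrazone of 11, (2R,3R) by CIP with unchanged spatial arrangement (not isolated) | NN=C[C@@]1(C)O[C@@H]1Cc1c(OCOC)cc2occ(-c3ccc(OCOC)c(OCOC)c3)c(=O)c2c1OCC=C(C)C | intermediate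
13 | 3-[3,4-bis(methoxymethoxy)phenyl]-6-[(2R)-2-hydroxy-3-methylbut-3-enyl]-7-(methoxymethoxy)-5-(3-methylbut-2-enyloxy)-4H-chromen-4-one | C=C(C)[C@H](O)Cc1c(OCOC)cc2occ(-c3ccc(OCOC)c(OCOC)c3)c(=O)c2c1OCC=C(C)C | intermediate
14 | 6-[(2R)-2-hydroxy-3-methylbut-3-enyl]-6-(2-methylbut-3-en-2-yl)-3-[3,4-bis(methoxymethoxy)phenyl]-7-(methoxymethoxy)-6H-chromene-4,5-dione (C6 epimers, not isolated) | C=C(C)[C@H](O)CC1(C(C)(C)C=C)C(OCOC)=CC2=C(C1=O)C(=O)C(c1ccc(OCOC)c(OCOC)c1)=CO2 | intermediate
15 | 3-[3,4-bis(methoxymethoxy)phenyl]-5-hydroxy-6-[(2R)-2-hydroxy-3-methylbut-3-enyl]-7-(methoxymethoxy)-8-(3-methylbut-2-enyl)-4H-chromen-4-one | C=C(C)[C@H](O)Cc1c(OCOC)c(CC=C(C)C)c2occ(-c3ccc(OCOC)c(OCOC)c3)c(=O)c2c1O | intermediate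
16 | 3-(3,4-dihydroxyphenyl)-5,7-dihydroxy-6-[(2R)-2-hydroxy-3-methylbut-3-en-1-yl]-8-(3-methylbut-2-en-1-yl)-4H-chromen-4-one | C=C(C)[C@H](O)Cc1c(O)c(CC=C(C)C)c2occ(-c3ccc(O)c(O)c3)c(=O)c2c1O | target

**Step count and risks**

Total step count: 9. Longest linear sequence: 9 (the route is fully linear).

The three steps most likely to fail:

Step 7 (the proposed new step). The risks are attack of hydrazine on the isoflavone C2 (ring opening to a pyrazole), diimide formed from leftover H2O2, and erosion of ee through dienamine-mediated E/Z scrambling of the γ-benzylic enal. The fallback sets out from 10 and returns at 13 and uses only known reactions. The epoxidation is run as a separate, isolated operation with the same amine/phosphate catalyst and aqueous H2O2 (a known reaction of α-branched enals) to give epoxy aldehyde 11. Reduction with NaBH4 in MeOH at 0 °C gives the (2R,3R)-epoxy alcohol F1. Iodination with I2, PPh3 and imidazole in CH2Cl2 at 0 °C gives the (2S,3R)-epoxy iodide F2. Zinc dust in EtOH at 60 °C then effects reductive ring opening, which again breaks only the C2–O bond and gives 13 with the same (R) centre and no hydrazine.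

Step 8. The risks are that the ipso [3,3] shift onto the substituted C6 is slow, that the prenyl ether ionises instead, or that the free alcohol ties up the europium catalyst or traps the dienone. The fallback sets out from 10 and returns at 15 by doing the rearrangement before the alcohol exists. Eu(fod)3 in PhCl at 80 °C converts 10 into the 8-prenyl-5-hydroxy enal F3. The step 7 sequence is then run on F3, through the (2S,3R)-epoxy aldehyde F4 and its hydrazone F5 (neither isolated), relying on the chelated 5-OH being too poor a nucleophile to add to the iminium, and gives 15 directly.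

Step 5. The risks are low conversion with the 1,1-disubstituted partner at a doubly ortho-substituted allyl arene, E/Z mixtures, and isomerisation of the o-allylphenol. The fallback sets out from 8 and returns at 9. Lemieux–Johnson cleavage (OsO4 cat., NaIO4, 2,6-lutidine, dioxane–H2O, rt) gives the arylacetaldehyde F6. Wittig olefination with the stabilised ylide 2-(triphenylphosphoranylidene)propanal in toluene at 80 °C gives the (E)-enal 9.

Further compounds
F1 | step 7 | [(2R,3R)-2-methyl-3-{[5-O-prenyl-7,3',4'-tri-O-MOM-orobol-6-yl]methyl}oxiran-2-yl]methanol (epoxy alcohol) | OC[C@@]1(C)O[C@@H]1Cc1c(OCOC)cc2occ(-c3ccc(OCOC)c(OCOC)c3)c(=O)c2c1OCC=C(C)C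
F2 | step 7 | (2S,3R)-2-(iodomethyl)-2-methyl-3-{[5-O-prenyl-7,3',4'-tri-O-MOM-orobol-6-yl]methyl}oxirane (epoxy iodide) | IC[C@@]1(C)O[C@@H]1Cc1c(OCOC)cc2occ(-c3ccc(OCOC)c(OCOC)c3)c(=O)c2c1OCC=C(C)C
F3 | step 8 | (E)-4-{3-[3,4-bis(methoxymethoxy)phenyl]-5-hydroxy-7-(methoxymethoxy)-8-(3-methylbut-2-enyl)-4-oxo-4H-chromen-6-yl}-2-methylbut-2-enal | O=C/C(C)=C/Cc1c(OCOC)c(CC=C(C)C)c2occ(-c3ccc(OCOC)c(OCOC)c3)c(=O)c2c1O
F4 | step 8 | (2S,3R)-2-methyl-3-{[8-prenyl-7,3',4'-tri-O-MOM-orobol-6-yl]methyl}oxirane-2-carbaldehyde | O=C[C@@]1(C)O[C@@H]1Cc1c(OCOC)c(CC=C(C)C)c2occ(-c3ccc(OCOC)c(OCOC)c3)c(=O)c2c1O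
F5 | step 8 | hydrazone of F4 | NN=C[C@@]1(C)O[C@@H]1Cc1c(OCOC)c(CC=C(C)C)c2occ(-c3ccc(OCOC)c(OCOC)c3)c(=O)c2c1O
F6 | step 5 | 2-{3-[3,4-bis(methoxymethoxy)phenyl]-5-hydroxy-7-(methoxymethoxy)-4-oxo-4H-chromen-6-yl}acetaldehyde | O=CCc1c(OCOC)cc2occ(-c3ccc(OCOC)c(OCOC)c3)c(=O)c2c1O
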